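The route disconnects the C2–C3 bond of the pyranone ring (ring C). C2 is benzylic to ring B and bonded to the ring oxygen O1, so its C–H bonds are doubly activated, while C3 sits alpha to the C4 ketone and can be a metal carbenoid. The precursor is therefore an open aryl benzyl ether: a prenylated ring A acetophenone, O-alkylated at O1 with a prenylated ring B benzyl bromide and converted into its diazomethyl ketone. A chiral dirhodium carboxylate then inserts the C3 carbenoid into one enantiotopic C2–H bond, closing ring C and setting the 2S centre in one operation; acid then removes three methoxymethyl groups.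

Key step: step 9

Remark: compounds 1 and 6 are taken as catalogue compounds. The sense of induction of the rhodium catalyst in step 9 cannot be predicted with certainty for this substrate and is to be fixed by a test run; the enantiomer of Rh2(PTTL)4 used is the one that gives the 2S product.

Step 1
Reactants: 1 3-bromo-4,5-dihydroxybenzaldehyde
Product: 2 3-bromo-4,5-bis(methoxymethoxy)benzaldehyde
Conditions: MOMCl (2.5 equiv), K2CO3, acetone, 0 °C to rt
Reagents that add atoms: chloromethyl methyl ether (MOMCl), COCCl
Why: Williamson-type MOM protection, in which both catechol phenoxides are alkylated by the reactive chloromethyl ether while the aldehyde and the aryl bromide are inert.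

Step 2
Reactants: 2 3-bromo-4,5-bis(methoxymethoxy)benzaldehyde
Product: 3 3,4-bis(methoxymethoxy)-5-(3-methylbut-2-en-1-yl)benzaldehyde
Conditions: tributyl(prenyl)stannane, Pd(PPh3)4 (5 mol %), DMF, 95 °C
Reagents that add atoms: tributyl(3-methylbut-2-en-1-yl)stannane, CCCC[Sn](CCCC)(CCCC)CC=C(C)C
Why: Stille cross-coupling, in which oxidative addition of zerovalent palladium into the C–Br bond, transfer of the prenyl group from tin and reductive elimination should give the linear prenyl arene, with the aldehyde and MOM acetals tolerated.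

Step 3
Reactants: 3 3,4-bis(methoxymethoxy)-5-(3-methylbut-2-en-1-yl)benzaldehyde
Product: 4 [3,4-bis(methoxymethoxy)-5-(3-methylbut-2-en-1-yl)phenyl]methanol
Conditions: NaBH4, MeOH, 0 °C
Reagents that add atoms: none
Why: Chemoselective hydride reduction of the aromatic aldehyde, which leaves the alkene and the acetals untouched.

Step 4
Reactants: 4 [3,4-bis(methoxymethoxy)-5-(3-methylbut-2-en-1-yl)phenyl]methanol
Product: 5 5-(bromomethyl)-1,2-bis(methoxymethoxy)-3-(3-methylbut-2-en-1-yl)benzene
Conditions: CBr4, PPh3, CH2Cl2, 0 °C; used at once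
Reagents that add atoms: carbon tetrabromide, BrC(Br)(Br)Br
Why: Appel reaction, in which the alcohol is activated as an alkoxyphosphonium ion and displaced by bromide under neutral conditions that spare the MOM acetals and the prenyl alkene.

Step 5
Reactants: 6 1-[2,4-dihydroxy-3-(prop-2-en-1-yl)phenyl]ethanone (3'-allyl-2',4'-dihydroxyacetophenone)
Product: 7 1-[2-hydroxy-4-(methoxymethoxy)-3-(prop-2-en-1-yl)phenyl]ethanone
Conditions: MOMCl (1.1 equiv), K2CO3, acetone, rt
Reagents that add atoms: chloromethyl methyl ether (MOMCl), COCCl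
Why: Chemoselective MOM protection, since the 4-OH para to the acetyl group is the more acidic and accessible phenol while the 2-OH is held in a hydrogen bond to the ketone and stays free.

Step 6
Reactants: 7 1-[2-hydroxy-4-(methoxymethoxy)-3-(prop-2-en-1-yl)phenyl]ethanone
Product: 8 1-[2-hydroxy-4-(methoxymethoxy)-3-(3-methylbut-2-en-1-yl)phenyl]ethanone
Conditions: 2-methylbut-2-ene (large excess), second-generation Grubbs catalyst RuCl2(=CHPh)(PCy3)(H2IMes) (3 mol %), CH2Cl2, 40 °C
Reagents that add atoms: 2-methylbut-2-ene, CC=C(C)C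
Why: Olefin cross-metathesis, in which the terminal allyl alkene exchanges its methylene for the isopropylidene unit of the excess partner with loss of propene, and the trisubstituted product is inert to further metathesis.

Step 7
Reactants: 8 1-[2-hydroxy-4-(methoxymethoxy)-3-(3-methylbut-2-en-1-yl)phenyl]ethanone; 5 5-(bromomethyl)-1,2-bis(methoxymethoxy)-3-(3-methylbut-2-en-1-yl)benzene
Product: 9 1-[2-{[3,4-bis(methoxymethoxy)-5-(3-methylbut-2-en-1-yl)phenyl]methoxy}-4-(methoxymethoxy)-3-(3-methylbut-2-en-1-yl)phenyl]ethanone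
Conditions: K2CO3, n-Bu4NI (cat.), DMF, 50 °C
Reagents that add atoms: none
Why: Williamson ether synthesis, in which the hindered, hydrogen-bonded phenoxide of 8 is O-alkylated by the reactive primary benzylic bromide in a bimolecular substitution in a polar aprotic solvent.

Step 8
Reactants: 9 1-[2-{[3,4-bis(methoxymethoxy)-5-(3-methylbut-2-en-1-yl)phenyl]methoxy}-4-(methoxymethoxy)-3-(3-methylbut-2-en-1-yl)phenyl]ethanone
Product: 11 2-diazo-1-[2-{[3,4-bis(methoxymethoxy)-5-(3-methylbut-2-en-1-yl)phenyl]methoxy}-4-(methoxymethoxy)-3-(3-methylbut-2-en-1-yl)phenyl]ethanone, via trifluoroacetyl diketone 10 (not isolated)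
Conditions: LiN(SiMe3)2, THF, −78 °C, then CF3CO2CH2CF3; cold dilute aq. HCl work-up; then MsN3, Et3N, H2O (1 equiv), MeCN, rt
Reagents that add atoms: methanesulfonyl azide, CS(=O)(=O)N=[N+]=[N-]; 2,2,2-trifluoroethyl trifluoroacetate, O=C(OCC(F)(F)F)C(F)(F)F (its trifluoroacetyl group appears only in 10)
Why: Regitz diazo transfer in its detrifluoroacetylative form, in which the lithium enolate of the methyl ketone is trifluoroacetylated to the activated 1,3-diketone 10, which takes the diazo group from the sulfonyl azide and loses the trifluoroacetyl group as the N-sulfonyl amide.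

Step 9
Reactants: 11 2-diazo-1-[2-{[3,4-bis(methoxymethoxy)-5-(3-methylbut-2-en-1-yl)phenyl]methoxy}-4-(methoxymethoxy)-3-(3-methylbut-2-en-1-yl)phenyl]ethanone
Product: 12 (2S)-2-[3,4-bis(methoxymethoxy)-5-(3-methylbut-2-en-1-yl)phenyl]-7-(methoxymethoxy)-8-(3-methylbut-2-en-1-yl)-2,3-dihydro-4H-chromen-4-one
Conditions: Rh2(PTTL)4 (dirhodium tetrakis[N-phthaloyl-tert-leucinate], 1 mol %; catalyst antipode chosen for the 2S product), 4 Å MS, CH2Cl2, 0 °C, slow addition of 11 (final 0.01 M)
Reagents that add atoms: none
Why: Loss of N2 from 11 gives an electrophilic dirhodium carbenoid at C3, which inserts into one of the two enantiotopic C–H bonds of the O1–CH2–aryl methylene through a three-centre, hydride-transfer-like transition state and so forms the C2–C3 bond. The closest known reaction type is the enantioselective intramolecular C–H insertion of 2-alkoxyaryl alpha-diazo ketones to chroman-4-ones, and of 2-benzyloxyaryl diazoacetates to 2-aryl-2,3-dihydrobenzofurans, under chiral dirhodium carboxylates. Ring C closes by a 1,6-insertion through a six-membered cyclic transition state in which the carbenoid carbon, C4, C4a, C8a, O1 and C2 become the ring atoms. The new C2 stereocentre is set under catalyst control, the chiral pocket of the tert-leucinate ligands deciding which enantiotopic hydrogen reaches the carbenoid, and no other stereocentre is present to interfere. The step needs site selectivity for this C–H bond over ylide formation at O1 followed by a 1,2-benzyl shift, over cyclopropanation of the two prenyl alkenes and over the MOM methylenes. The substrate should secure it because the C2–H bonds are activated by both O1 and the electron-rich ring B, O1 is a weak donor as part of a vinylogous aryl ester, and no alkene or MOM group can reach the carbenoid through a small ring, while slow addition at high dilution suppresses bimolecular paths.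

Step 10
Reactants: 12 (2S)-2-[3,4-bis(methoxymethoxy)-5-(3-methylbut-2-en-1-yl)phenyl]-7-(methoxymethoxy)-8-(3-methylbut-2-en-1-yl)-2,3-dihydro-4H-chromen-4-one
Product: 13 (2S)-2-[3,4-dihydroxy-5-(3-methylbut-2-en-1-yl)phenyl]-7-hydroxy-8-(3-methylbut-2-en-1-yl)-2,3-dihydro-4H-chromen-4-one
Conditions: 3 M aq. HCl, MeOH, 40 °C
Reagents that add atoms: none
Why: Acid-catalysed solvolysis of the three aryl MOM acetals in methanol, under base-free conditions so that C2 is not scrambled by ring opening to the chalcone, and mild enough that the prenyl alkenes should survive.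

Compound list
1 | 3-bromo-4,5-dihydroxybenzaldehyde | O=Cc1cc(O)c(O)c(Br)c1 | starting material
2 | 3-bromo-4,5-bis(methoxymethoxy)benzaldehyde | O=Cc1cc(OCOC)c(OCOC)c(Br)c1 | intermediate
3 | 3,4-bis(methoxymethoxy)-5-(3-methylbut-2-en-1-yl)benzaldehyde | O=Cc1cc(OCOC)c(OCOC)c(CC=C(C)C)c1 | intermediate
4 | [3,4-bis(methoxymethoxy)-5-(3-methylbut-2-en-1-yl)phenyl]methanol | OCc1cc(OCOC)c(OCOC)c(CC=C(C)C)c1 | intermediate
5 | 5-(bromomethyl)-1,2-bis(methoxymethoxy)-3-(3-methylbut-2-en-1-yl)benzene | BrCc1cc(OCOC)c(OCOC)c(CC=C(C)C)c1 | intermediate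
6 | 1-[2,4-dihydroxy-3-(prop-2-en-1-yl)phenyl]ethanone | CC(=O)c1ccc(O)c(CC=C)c1O | starting material
7 | 1-[2-hydroxy-4-(methoxymethoxy)-3-(prop-2-en-1-yl)phenyl]ethanone | CC(=O)c1ccc(OCOC)c(CC=C)c1O | intermediate
8 | 1-[2-hydroxy-4-(methoxymethoxy)-3-(3-methylbut-2-en-1-yl)phenyl]ethanone | CC(=O)c1ccc(OCOC)c(CC=C(C)C)c1O | intermediate
9 | 1-[2-{[3,4-bis(methoxymethoxy)-5-(3-methylbut-2-en-1-yl)phenyl]methoxy}-4-(methoxymethoxy)-3-(3-methylbut-2-en-1-yl)phenyl]ethanone | CC(=O)c1ccc(OCOC)c(CC=C(C)C)c1OCc1cc(OCOC)c(OCOC)c(CC=C(C)C)c1 | intermediate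
10 | 1-[2-{[3,4-bis(methoxymethoxy)-5-(3-methylbut-2-en-1-yl)phenyl]methoxy}-4-(methoxymethoxy)-3-(3-methylbut-2-en-1-yl)phenyl]-4,4,4-trifluorobutane-1,3-dione | O=C(CC(=O)C(F)(F)F)c1ccc(OCOC)c(CC=C(C)C)c1OCc1cc(OCOC)c(OCOC)c(CC=C(C)C)c1 | intermediate
11 | 2-diazo-1-[2-{[3,4-bis(methoxymethoxy)-5-(3-methylbut-2-en-1-yl)phenyl]methoxy}-4-(methoxymethoxy)-3-(3-methylbut-2-en-1-yl)phenyl]ethanone | [N-]=[N+]=CC(=O)c1ccc(OCOC)c(CC=C(C)C)c1OCc1cc(OCOC)c(OCOC)c(CC=C(C)C)c1 | intermediate
12 | (2S)-2-[3,4-bis(methoxymethoxy)-5-(3-methylbut-2-en-1-yl)phenyl]-7-(methoxymethoxy)-8-(3-methylbut-2-en-1-yl)-2,3-dihydro-4H-chromen-4-one | CC(C)=CCc1cc([C@@H]2CC(=O)c3ccc(OCOC)c(CC=C(C)C)c3O2)cc(OCOC)c1OCOC | intermediate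
13 | (2S)-2-[3,4-dihydroxy-5-(3-methylbut-2-en-1-yl)phenyl]-7-hydroxy-8-(3-methylbut-2-en-1-yl)-2,3-dihydro-4H-chromen-4-one | CC(C)=CCc1cc([C@@H]2CC(=O)c3ccc(O)c(CC=C(C)C)c3O2)cc(O)c1O | target

Total step count: 10.
Longest linear sequence: 8 steps (steps 1 to 4 and 7 to 10, from compound 1).

Steps most likely to fail

Step 9. The carbenoid may attack the lone pair of O1 instead of a C2–H bond, giving an oxonium ylide that undergoes a 1,2-benzyl shift and closes a five-membered ring, or the catalyst may discriminate poorly between the two enantiotopic hydrogens. The fallback uses known chemistry and a different bond construction, setting out from ketone 8 and aldehyde 3. Claisen–Schmidt condensation (KOH, EtOH, rt) should give the (E)-2'-hydroxychalcone F1. Oxa-Michael cyclisation (NaOAc, EtOH, reflux) should give the racemic tris-MOM flavanone F2. Kinetic resolution by asymmetric transfer hydrogenation (RuCl(p-cymene)[(R,R)-TsDPEN], HCO2H/Et3N, EtOAc, rt) is expected to reduce the 2R enantiomer to the cis-(2R,4R)-flavan-4-ol F3 and leave the 2S ketone untouched; the catalyst antipode is to be confirmed in a test run. The recovered ketone is 12, where the route is rejoined. If step 9 works but only the enantiomeric purity falls short, the same transfer hydrogenation applied to enriched 12 should remove the minor enantiomer.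

Step 10. Protic acid may add the free 7-OH and 4'-OH groups across the neighbouring prenyl alkenes (closure to dimethylchromans), or hydrate the alkenes, before all three acetals are cleaved. The fallback avoids Brønsted acid and sets out from 12. Me3SiOTf and 2,2'-bipyridyl in CH2Cl2 at 0 °C should convert the aryl MOM acetals into aryl silyl ethers, giving the tris(trimethylsilyl) ether F4. Any silyl enol ether formed at C4 involves C3 only and leaves C2 intact. Mild hydrolysis (H2O, MeOH, rt) should then give 13, where the route is rejoined.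

Step 2. Allyl transposition during the transfer of the prenyl group from tin to palladium may give the 1,1-dimethylallyl regioisomer, and oxidative addition into the hindered, electron-rich C–Br bond may be slow. The fallback sets out from 2 and separates C–C coupling from prenyl construction. Stille coupling with allyltributylstannane (Pd(PPh3)4, toluene, 100 °C), which has no regiochemical ambiguity, should give the allyl aldehyde F5. Cross-metathesis with 2-methylbut-2-ene (second-generation Grubbs catalyst, CH2Cl2, 40 °C), as in step 6, should then give 3, where the route is rejoined.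

Further compounds
F1 | step 9 | (E)-3-[3,4-bis(methoxymethoxy)-5-(3-methylbut-2-en-1-yl)phenyl]-1-[2-hydroxy-4-(methoxymethoxy)-3-(3-methylbut-2-en-1-yl)phenyl]prop-2-en-1-one | O=C(/C=C/c1cc(OCOC)c(OCOC)c(CC=C(C)C)c1)c1ccc(OCOC)c(CC=C(C)C)c1O
F2 | step 9 | racemic 2-[3,4-bis(methoxymethoxy)-5-(3-methylbut-2-en-1-yl)phenyl]-7-(methoxymethoxy)-8-(3-methylbut-2-en-1-yl)-2,3-dihydro-4H-chromen-4-one | CC(C)=CCc1cc(C2CC(=O)c3ccc(OCOC)c(CC=C(C)C)c3O2)cc(OCOC)c1OCOC
F3 | step 9 | (2R,4R)-2-[3,4-bis(methoxymethoxy)-5-(3-methylbut-2-en-1-yl)phenyl]-7-(methoxymethoxy)-8-(3-methylbut-2-en-1-yl)-3,4-dihydro-2H-chromen-4-ol | CC(C)=CCc1cc([C@H]2C[C@@H](O)c3ccc(OCOC)c(CC=C(C)C)c3O2)cc(OCOC)c1OCOC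
F4 | step 10 | (2S)-2-[3,4-bis(trimethylsilyloxy)-5-(3-methylbut-2-en-1-yl)phenyl]-7-(trimethylsilyloxy)-8-(3-methylbut-2-en-1-yl)-2,3-dihydro-4H-chromen-4-one | CC(C)=CCc1cc([C@@H]2CC(=O)c3ccc(O[Si](C)(C)C)c(CC=C(C)C)c3O2)cc(O[Si](C)(C)C)c1O[Si](C)(C)C
F5 | step 2 | 3,4-bis(methoxymethoxy)-5-(prop-2-en-1-yl)benzaldehyde | O=Cc1cc(OCOC)c(OCOC)c(CC=C)c1
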